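**Plan**
- Retrosynthesis: first the C6–C(=O) aryl ketone bond is cut (C6 aryllithium plus an N-methoxy-N-methyl benzamide), then the pyran bonds O1–C2 and C4–C4a (3-methylbut-2-enal on a phenol), then ring A at C8a–C8, C6–C7 and C4a–C8a.
- Ring A permits the last cut because it is a 1,3,5-trioxygenated benzene (oxygen on C5, C7, C8a) whose prenylated C8 sits between the oxygen-bearing C7 and C8a. C7–C8 is a prenyl-substituted siloxyalkyne; C8a, C6, C5 and C4a are the four carbons of a 3-methoxy vinylketene.
- Forward: diazo enone 5 and siloxyalkyne 11 (two steps each) are joined by a photochemical benzannulation to phenol 16, which has ring A complete and its free OH (future O1) distinguished from the silyl ether (future C7 oxygen).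
- The pyran ring is then fused at the free phenol, the silyl ether is exchanged for a MOM ether, C6 is lithiated and acylated, and both MOM groups are removed.
- The target has no stereocentre; all control is regiochemical (orientation of the ketene–alkyne union, one free ortho position for pyran fusion, one aryl C–H for lithiation).

Key step: step 5

Assumption: methyl 4-hydroxybenzoate is taken as the purchased source of the 4-hydroxybenzoyl unit and ethynylmagnesium bromide is bought as its THF solution; diazo ketone 5, being small, is handled cold and in solution.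

**Step 1**
Reactants: 1 3,3-dimethoxybutan-2-one
Product: 2 3-methoxybut-3-en-2-one
Conditions: p-TsOH·H2O (cat.), hydroquinone (trace), neat, 140–150 °C, MeOH distilled off; then distillation
Reagents that add atoms: none
Why: Acid-catalysed ketal-to-enol-ether elimination of methanol, driven by removal of MeOH, should give the 2-methoxy enone as the only possible enol ether because the ketal carbon has hydrogens only on its methyl neighbour.

**Step 2**
Reactants: 2 3-methoxybut-3-en-2-one
Product: 5 1-diazo-3-methoxybut-3-en-2-one, via lithium enolate 3 (not isolated), via trifluoroacetyl diketone 4 (not isolated)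
Conditions: LiN(SiMe3)2, THF, −78 °C; CF3CO2CH2CF3, −78 °C; dilute HCl work-up, crude 4 used directly; MsN3, Et3N, H2O, MeCN, rt
Reagents that add atoms: methanesulfonyl azide, CS(=O)(=O)N=[N+]=[N-]
Why: Detrifluoroacetylative diazo transfer (a Regitz-type transfer to a trifluoroacetyl-activated ketone) is the standard entry to diazomethyl enones; the acetyl methyl is the only enolizable site and no diazomethane, which would add to the enone, is needed.

**Step 3**
Reactants: 6 prenyl bromide (1-bromo-3-methylbut-2-ene); 7 ethynylmagnesium bromide
Product: 8 5-methylhex-4-en-1-yne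
Conditions: CuCl (cat.), THF, 0 → 50 °C, excess of 7; fractional distillation
Reagents that add atoms: none
Why: Copper-catalysed allyl–alkynyl Grignard coupling should occur at the unhindered primary carbon of the prenyl halide, and the excess of acetylide suppresses double alkylation.

**Step 4**
Reactants: 8 5-methylhex-4-en-1-yne
Product: 11 triisopropyl[(5-methylhex-4-en-1-yn-1-yl)oxy]silane, via lithium acetylide 9 (not isolated), via lithium ynolate 10 (not isolated)
Conditions: n-BuLi, THF, −78 °C; t-BuOOLi (from t-BuOOH and LiN(SiMe3)2), −78 → 0 °C; i-Pr3SiOTf, −78 °C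
Reagents that add atoms: tert-butyl hydroperoxide, CC(C)(C)OO; triisopropylsilyl trifluoromethanesulfonate, CC(C)[Si](C(C)C)(C(C)C)OS(=O)(=O)C(F)(F)F
Why: Oxidation of a lithium acetylide by lithium tert-butyl peroxide is the established route to lithium ynolates, and O-silylation with the bulky triisopropylsilyl triflate should give the isolable siloxyalkyne; only the acetylenic C–H is removed by one equivalent of base.

**Step 5**
Reactants: 5 1-diazo-3-methoxybut-3-en-2-one; 11 triisopropyl[(5-methylhex-4-en-1-yn-1-yl)oxy]silane
Product: 16 5-methoxy-2-(3-methylbut-2-enyl)-3-(triisopropylsilyloxy)phenol, via vinylketene 12 (not isolated), via vinylcyclobutenone 13 (not isolated), via dienylketene 14 (not isolated), via cyclohexadienone 15 (not isolated)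
Conditions: hν (254 nm, low-pressure Hg lamps, Vycor), degassed ClCH2CH2Cl, rt; then 80 °C
Reagents that add atoms: none
Why: Irradiation expels N2 from 5, and the photochemical Wolff rearrangement gives vinylketene 12, which adds to the electron-rich ynol ether 11 in a regioselective [2+2] cycloaddition to vinylcyclobutenone 13; light or the final warming opens 13 by 4π electrocyclic cleavage to dienylketene 14. Ring A then closes by a thermal disrotatory 6π electrocyclization (C8a to C4a) to dienone 15, which tautomerizes to phenol 16, so the ring bonds C8a–C8, C6–C7 and C4a–C8a arise in one operation. The closest known reaction type is the Danheiser benzannulation in its photochemical Wolff variant, in which α-diazo enones and triisopropylsiloxyalkynes give resorcinol monosilyl ethers; the methoxy group on the internal vinyl carbon is a spectator that ends as the C5 ether. No stereocentre is created (the ring CH of 13 is transient). The selectivity needed is the orientation of the [2+2] step, secured by the polarity of the ynol ether: its nucleophilic prenyl-bearing carbon bonds to the electrophilic ketene carbonyl carbon and so places the prenyl group between the phenol and silyloxy carbons, while the trisubstituted prenyl alkene is a far poorer ketenophile and should stay untouched.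

**Step 6**
Reactants: 16 5-methoxy-2-(3-methylbut-2-enyl)-3-(triisopropylsilyloxy)phenol; 17 3-methylbut-2-enal
Product: 19 triisopropyl{[5-methoxy-2,2-dimethyl-8-(3-methylbut-2-enyl)-2H-chromen-7-yl]oxy}silane, via ortho-quinone methide 18 (not isolated)
Conditions: ethylenediammonium diacetate (20 mol %), xylene, 140 °C
Reagents that add atoms: none
Why: Amine-salt-catalysed Knoevenagel-type condensation of the enal at the only free ortho carbon of the phenol (activated by three oxygens) followed by oxa-6π electrocyclization of the ortho-quinone methide is the usual formal [3+3] chromene annulation; the other ortho position is blocked by the prenyl group and the silyl ether rules out a second annulation.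

**Step 7**
Reactants: 19 triisopropyl{[5-methoxy-2,2-dimethyl-8-(3-methylbut-2-enyl)-2H-chromen-7-yl]oxy}silane
Product: 20 5-methoxy-2,2-dimethyl-8-(3-methylbut-2-enyl)-2H-chromen-7-ol
Conditions: Bu4NF, AcOH, THF, 0 °C → rt
Reagents that add atoms: none
Why: Fluoride-induced cleavage of the aryl silyl ether, buffered with acetic acid, should leave the chromene, prenyl and methyl ether groups untouched.

**Step 8**
Reactants: 20 5-methoxy-2,2-dimethyl-8-(3-methylbut-2-enyl)-2H-chromen-7-ol
Product: 22 5-methoxy-7-(methoxymethoxy)-2,2-dimethyl-8-(3-methylbut-2-enyl)-2H-chromene, via sodium phenoxide 21 (not isolated)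
Conditions: NaH, DMF, 0 °C; MOMCl, 0 °C → rt
Reagents that add atoms: chloromethyl methyl ether, COCCl
Why: O-alkylation of the phenoxide (Williamson-type) installs the MOM ether, chosen because it is a strong directing group for ortho-lithiation and, unlike the silyl ether, cannot migrate from oxygen to a neighbouring carbanion.

**Step 9**
Reactants: 23 methyl 4-hydroxybenzoate
Product: 25 methyl 4-(methoxymethoxy)benzoate, via sodium phenoxide 24 (not isolated)
Conditions: NaH, THF/DMF, 0 °C; MOMCl, 0 °C → rt
Reagents that add atoms: chloromethyl methyl ether, COCCl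
Why: Routine Williamson-type MOM protection of a phenol; the ester is inert to the phenoxide and the alkylating agent.

**Step 10**
Reactants: 25 methyl 4-(methoxymethoxy)benzoate
Product: 26 N-methoxy-4-(methoxymethoxy)-N-methylbenzamide
Conditions: MeNHOMe·HCl, i-PrMgCl, THF, −20 → 0 °C
Reagents that add atoms: N,O-dimethylhydroxylamine hydrochloride, CNOC.Cl
Why: Aminolysis of the ester by the chloromagnesium amide formed in the flask is the standard one-step conversion of esters into Weinreb amides, and the MOM ether tolerates the Grignard base.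

**Step 11**
Reactants: 22 5-methoxy-7-(methoxymethoxy)-2,2-dimethyl-8-(3-methylbut-2-enyl)-2H-chromene; 26 N-methoxy-4-(methoxymethoxy)-N-methylbenzamide
Product: 29 [5-methoxy-7-(methoxymethoxy)-2,2-dimethyl-8-(3-methylbut-2-enyl)-2H-chromen-6-yl][4-(methoxymethoxy)phenyl]methanone, via aryllithium 27 (not isolated), via tetrahedral adduct 28 (not isolated)
Conditions: n-BuLi, THF, −20 → 0 °C; 26, −78 °C → rt; H2O
Reagents that add atoms: none
Why: Directed ortho-metalation removes the only aryl hydrogen, C6–H, which is flanked by the OMe and OMOM groups, and the Weinreb ketone synthesis stops at the chelated tetrahedral adduct so that the ketone is released only on work-up.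

**Step 12**
Reactants: 29 [5-methoxy-7-(methoxymethoxy)-2,2-dimethyl-8-(3-methylbut-2-enyl)-2H-chromen-6-yl][4-(methoxymethoxy)phenyl]methanone
Product: 30 Vismiaphenone F
Conditions: HCl (ca. 1 M in MeOH), rt → 40 °C
Reagents that add atoms: none
Why: Acid-catalysed acetal exchange with methanol removes both MOM ethers; the mild acid and temperature, and the hydrogen bond of the liberated C7 hydroxyl to the ketone, should keep the prenyl group from cyclizing and the chromene alkene from adding methanol.

**Compound list**
1 | 3,3-dimethoxybutan-2-one | CC(=O)C(C)(OC)OC | starting material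
2 | 3-methoxybut-3-en-2-one | CC(=O)C(=C)OC | intermediate
3 | lithium 3-methoxybuta-1,3-dien-2-olate (kinetic enolate of 2; not isolated) | [Li]OC(=C)C(=C)OC | intermediate
4 | 1,1,1-trifluoro-5-methoxyhex-5-ene-2,4-dione (not isolated) | C=C(OC)C(=O)CC(=O)C(F)(F)F | intermediate
5 | 1-diazo-3-methoxybut-3-en-2-one | C=C(OC)C(=O)C=[N+]=[N-] | intermediate
6 | prenyl bromide (1-bromo-3-methylbut-2-ene) | CC(C)=CCBr | starting material
7 | ethynylmagnesium bromide | C#C[Mg]Br | starting material
8 | 5-methylhex-4-en-1-yne | C#CCC=C(C)C | intermediate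
9 | (5-methylhex-4-en-1-yn-1-yl)lithium (not isolated) | [Li]C#CCC=C(C)C | intermediate
10 | lithium 5-methylhex-4-en-1-yn-1-olate (ynolate; not isolated) | [Li]OC#CCC=C(C)C | intermediate
11 | triisopropyl[(5-methylhex-4-en-1-yn-1-yl)oxy]silane | CC(C)=CCC#CO[Si](C(C)C)(C(C)C)C(C)C | intermediate
12 | 3-methoxybuta-1,3-dien-1-one (vinylketene; not isolated) | C=C(OC)C=C=O | intermediate
13 | 4-(1-methoxyethenyl)-2-(3-methylbut-2-enyl)-3-(triisopropylsilyloxy)cyclobut-2-en-1-one (racemic, transient; not isolated) | C=C(OC)C1C(=O)C(CC=C(C)C)=C1O[Si](C(C)C)(C(C)C)C(C)C | intermediate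
14 | (3E)-5-methoxy-2-(3-methylbut-2-enyl)-3-(triisopropylsilyloxy)hexa-1,3,5-trien-1-one (dienylketene, vinyl group cis to the ketene-bearing carbon; not isolated) | O=C=C(CC=C(C)C)/C(O[Si](C(C)C)(C(C)C)C(C)C)=C\C(OC)=C | intermediate
15 | 5-methoxy-2-(3-methylbut-2-enyl)-3-(triisopropylsilyloxy)cyclohexa-2,4-dien-1-one (not isolated) | COC1=CC(O[Si](C(C)C)(C(C)C)C(C)C)=C(CC=C(C)C)C(=O)C1 | intermediate
16 | 5-methoxy-2-(3-methylbut-2-enyl)-3-(triisopropylsilyloxy)phenol | COc1cc(O)c(CC=C(C)C)c(O[Si](C(C)C)(C(C)C)C(C)C)c1 | intermediate
17 | 3-methylbut-2-enal | CC(C)=CC=O | starting material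
18 | 5-methoxy-6-(3-methylbut-2-en-1-ylidene)-2-(3-methylbut-2-enyl)-3-(triisopropylsilyloxy)cyclohexa-2,4-dien-1-one (ortho-quinone methide; not isolated) | O=C1C(CC=C(C)C)=C(O[Si](C(C)C)(C(C)C)C(C)C)C=C(OC)C1=CC=C(C)C | intermediate
19 | triisopropyl{[5-methoxy-2,2-dimethyl-8-(3-methylbut-2-enyl)-2H-chromen-7-yl]oxy}silane | COc1cc(O[Si](C(C)C)(C(C)C)C(C)C)c(CC=C(C)C)c2OC(C)(C)C=Cc12 | intermediate
20 | 5-methoxy-2,2-dimethyl-8-(3-methylbut-2-enyl)-2H-chromen-7-ol | COc1cc(O)c(CC=C(C)C)c2OC(C)(C)C=Cc12 | intermediate
21 | sodium 5-methoxy-2,2-dimethyl-8-(3-methylbut-2-enyl)-2H-chromen-7-olate (not isolated) | COc1cc([O-])c(CC=C(C)C)c2OC(C)(C)C=Cc12.[Na+] | intermediate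
22 | 5-methoxy-7-(methoxymethoxy)-2,2-dimethyl-8-(3-methylbut-2-enyl)-2H-chromene | COCOc1cc(OC)c2C=CC(C)(C)Oc2c1CC=C(C)C | intermediate
23 | methyl 4-hydroxybenzoate | COC(=O)c1ccc(O)cc1 | starting material
24 | sodium 4-(methoxycarbonyl)phenolate (not isolated) | COC(=O)c1ccc([O-])cc1.[Na+] | intermediate
25 | methyl 4-(methoxymethoxy)benzoate | COCOc1ccc(cc1)C(=O)OC | intermediate
26 | N-methoxy-4-(methoxymethoxy)-N-methylbenzamide | COCOc1ccc(cc1)C(=O)N(C)OC | intermediate
27 | [5-methoxy-7-(methoxymethoxy)-2,2-dimethyl-8-(3-methylbut-2-enyl)-2H-chromen-6-yl]lithium (not isolated) | [Li]c1c(OC)c2C=CC(C)(C)Oc2c(CC=C(C)C)c1OCOC | intermediate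
28 | lithium alkoxide of the N-methoxy-N-methyl hemiaminal from 27 and 26 (tetrahedral adduct, racemic, transient; not isolated) | CON(C)C(O[Li])(c1ccc(OCOC)cc1)c1c(OC)c2C=CC(C)(C)Oc2c(CC=C(C)C)c1OCOC | intermediate
29 | [5-methoxy-7-(methoxymethoxy)-2,2-dimethyl-8-(3-methylbut-2-enyl)-2H-chromen-6-yl][4-(methoxymethoxy)phenyl]methanone | COCOc1ccc(cc1)C(=O)c1c(OC)c2C=CC(C)(C)Oc2c(CC=C(C)C)c1OCOC | intermediate
30 | Vismiaphenone F, [7-hydroxy-5-methoxy-2,2-dimethyl-8-(3-methylbut-2-enyl)-2H-chromen-6-yl](4-hydroxyphenyl)methanone | COc1c2c(c(CC=C(C)C)c(O)c1C(=O)c1ccc(O)cc1)OC(C)(C)C=C2 | target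

**Count**
Total steps: 12. Longest linear sequence: 8 steps (steps 1, 2, 5, 6, 7, 8, 11, 12; the branch through steps 3 and 4 is equally long).

**Steps most likely to fail**

1. Step 5. The photogenerated methoxy vinylketene may be captured too slowly by the ynol ether, so that ketene dimerization and photodegradation of the enol ether or of the phenol product outrun ring formation. The fallback builds the same ring A pattern by directed metalation; it sets out from prenyl bromide 6 and returns to the route at chromenol 20. Purchased 5-methoxybenzene-1,3-diol F1 would be converted with NaH and MOMCl into 1-methoxy-3,5-bis(methoxymethoxy)benzene F2. Lithiation of F2 with n-BuLi in THF at 0 °C should occur between the two MOM ethers, the stronger pair of directing groups, and alkylation with 6 would give 5-methoxy-1,3-bis(methoxymethoxy)-2-(3-methylbut-2-enyl)benzene F3. Mild methanolic HCl would then free the symmetric 5-methoxy-2-(3-methylbut-2-enyl)benzene-1,3-diol F4. Because F4 is symmetric, annulation with one equivalent of 3-methylbut-2-enal 17 under ethylenediammonium diacetate catalysis can give only chromenol 20, from which steps 8, 11 and 12 follow unchanged.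

2. Step 6. C-alkylation of the hindered monophenol by the enal may be sluggish at the temperature the annulation needs, and the ortho-prenyl phenol may cyclize to a chroman under prolonged heating with the acidic catalyst. The fallback forms the pyran by a propargyl Claisen rearrangement; it sets out from phenol 16 and returns at chromene 19. O-Alkylation of 16 with 3-chloro-3-methylbut-1-yne (K2CO3, KI, CuI cat., acetone, 60 °C) would give triisopropyl[5-methoxy-3-(2-methylbut-3-yn-2-yloxy)-2-(3-methylbut-2-enyl)phenoxy]silane F5. Heating F5 in N,N-diethylaniline at about 180 °C should bring about [3,3] rearrangement to the only free ortho carbon, enolization, a 1,5-hydrogen shift and oxa-6π closure to 19.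

3. Step 11. Acyl transfer from the N-methoxy amide to the doubly ortho-substituted aryllithium may be incomplete, with base-induced loss of formaldehyde from the amide competing. The fallback changes the oxidation level of the electrophile; it sets out from amide 26 and chromene 22 (through aryllithium 27) and returns at ketone 29. Reduction of 26 with i-Bu2AlH at −78 °C would give 4-(methoxymethoxy)benzaldehyde F6. Addition of 27 to the far more electrophilic F6 should give the racemic carbinol [5-methoxy-7-(methoxymethoxy)-2,2-dimethyl-8-(3-methylbut-2-enyl)-2H-chromen-6-yl][4-(methoxymethoxy)phenyl]methanol F7. Oxidation of this doubly benzylic alcohol with MnO2 in CH2Cl2 would give 29.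

**Further compounds**
F1 | step 5 | 5-methoxybenzene-1,3-diol (purchased) | COc1cc(O)cc(O)c1
F2 | step 5 | 1-methoxy-3,5-bis(methoxymethoxy)benzene | COCOc1cc(OC)cc(OCOC)c1
F3 | step 5 | 5-methoxy-1,3-bis(methoxymethoxy)-2-(3-methylbut-2-enyl)benzene | COCOc1cc(OC)cc(OCOC)c1CC=C(C)C
F4 | step 5 | 5-methoxy-2-(3-methylbut-2-enyl)benzene-1,3-diol | COc1cc(O)c(CC=C(C)C)c(O)c1
F5 | step 6 | triisopropyl[5-methoxy-3-(2-methylbut-3-yn-2-yloxy)-2-(3-methylbut-2-enyl)phenoxy]silane | C#CC(C)(C)Oc1cc(OC)cc(O[Si](C(C)C)(C(C)C)C(C)C)c1CC=C(C)C
F6 | step 11 | 4-(methoxymethoxy)benzaldehyde | COCOc1ccc(C=O)cc1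
F7 | step 11 | [5-methoxy-7-(methoxymethoxy)-2,2-dimethyl-8-(3-methylbut-2-enyl)-2H-chromen-6-yl][4-(methoxymethoxy)phenyl]methanol (racemic) | COCOc1ccc(cc1)C(O)c1c(OC)c2C=CC(C)(C)Oc2c(CC=C(C)C)c1OCOC
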